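The route rests on cutting the cyclobutane bond between C1 (the only stereocentre, carrying the ester oxygen and C2 of the naphthazarin) and the neighbouring ring CMe2 carbon. Because the two carbons are also joined through two CH2 groups, an open chain with a benzylic carbamate at C1 and a tertiary pinacol boronic ester at CMe2 can close on boron and then contract: the tertiary carbon moves from boron to C1 as the carbamate leaves. One operation thus makes the crowded C1–CMe2 bond, the four-membered ring and the fully substituted stereocentre, the chirality coming from an (S)-carbinol set by asymmetric transfer hydrogenation. The naphthazarin is carried as its tetramethyl ether and unmasked last.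

Key step: step 9

Assumption: the target is one tautomer of a naphthazarin whose tautomers interconvert, so the 2- and 6-substituted quinone regioisomers lead to the same compound; the (S,S)-catalyst of step 5 is expected to give the (S)-carbinol by analogy with simple aryl alkyl ketones, to be confirmed on the Mosher esters.

Step 1
Reactants: 1 naphthazarin (5,8-dihydroxy-1,4-naphthoquinone)
Product: 3 1,4,5,8-tetramethoxynaphthalene, via leuco tetrol 2 (not isolated)
Conditions: Na2S2O4, NaOH, n-Bu4NBr, THF/H2O, N2, rt; then Me2SO4, rt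
Reagents that add atoms: dimethyl sulfate, COS(=O)(=O)OC
Why: Reductive methylation: Na2S2O4 reduces the quinone to the air-sensitive tetrol 2, whose four phenoxides are O-methylated in the same pot under phase transfer (Williamson ether synthesis).

Step 2
Reactants: 3 1,4,5,8-tetramethoxynaphthalene
Product: 5 1,4,5,8-tetramethoxynaphthalene-2-carbaldehyde, via aryl iminium salt 4 (not isolated)
Conditions: POCl3, DMF, CHCl3, 65 °C; then H2O
Reagents that add atoms: N,N-dimethylformamide, CN(C)C=O; water, O
Why: Vilsmeier–Haack formylation of a very electron-rich arene; the four free ring positions of 3 are equivalent and the first formyl group deactivates the system, so a single mono-aldehyde is expected after hydrolysis of 4.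

Step 3
Reactants: 5 1,4,5,8-tetramethoxynaphthalene-2-carbaldehyde; 6 4-bromo-2-methylbut-1-ene
Product: 8 racemic 4-methyl-1-(1,4,5,8-tetramethoxynaphthalen-2-yl)pent-4-en-1-ol, via Grignard reagent 7 (not isolated)
Conditions: 6, Mg, THF, rt; then 5, THF, 0 °C; aq NH4Cl
Reagents that add atoms: none
Why: Grignard addition of a primary homoallyl magnesium bromide to an aryl aldehyde assembles the whole side-chain skeleton; the carbinol is left racemic because its configuration is set in step 5.

Step 4
Reactants: 8 racemic 4-methyl-1-(1,4,5,8-tetramethoxynaphthalen-2-yl)pent-4-en-1-ol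
Product: 9 4-methyl-1-(1,4,5,8-tetramethoxynaphthalen-2-yl)pent-4-en-1-one
Conditions: MnO2, CH2Cl2, rt
Reagents that add atoms: none
Why: Benzylic alcohol oxidation with activated MnO2, mild enough to spare the 1,1-disubstituted alkene and the easily oxidised tetramethoxynaphthalene.

Step 5
Reactants: 9 4-methyl-1-(1,4,5,8-tetramethoxynaphthalen-2-yl)pent-4-en-1-one
Product: 10 (S)-4-methyl-1-(1,4,5,8-tetramethoxynaphthalen-2-yl)pent-4-en-1-ol
Conditions: RuCl[(S,S)-TsDPEN](p-cymene) (cat.), HCO2H/Et3N (5:2), 30 °C
Reagents that add atoms: none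
Why: Noyori asymmetric transfer hydrogenation: the ruthenium hydride/NH pair of the (S,S)-catalyst reduces the aryl ketone through an outer-sphere six-membered transition state organised by a CH/π contact with the naphthyl group, which should give the (S)-carbinol, and unlike a borane it leaves the isolated alkene alone.

Step 6
Reactants: 10 (S)-4-methyl-1-(1,4,5,8-tetramethoxynaphthalen-2-yl)pent-4-en-1-ol
Product: 11 (S)-4-methyl-1-(1,4,5,8-tetramethoxynaphthalen-2-yl)pent-4-en-1-yl N,N-diisopropylcarbamate
Conditions: i-Pr2NCOCl, Et3N, CH2Cl2, reflux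
Reagents that add atoms: N,N-diisopropylcarbamoyl chloride, CC(C)N(C(C)C)C(Cl)=O
Why: O-Carbamoylation under basic conditions does not break the C–O bond at the stereocentre, so the (S)-configuration is kept, and it installs the group that acidifies the benzylic proton and later leaves in step 9.

Step 7
Reactants: 11 (S)-4-methyl-1-(1,4,5,8-tetramethoxynaphthalen-2-yl)pent-4-en-1-yl N,N-diisopropylcarbamate
Product: 12 (S)-4-bromo-4-methyl-1-(1,4,5,8-tetramethoxynaphthalen-2-yl)pentyl N,N-diisopropylcarbamate
Conditions: Co(acac)2, t-BuOOH, Et3SiH, TsBr, n-PrOH, rt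
Reagents that add atoms: p-toluenesulfonyl bromide, Cc1ccc(cc1)S(=O)(=O)Br
Why: Mukaiyama-type hydrogen atom transfer hydrobromination: a cobalt hydride formed from the silane gives the tertiary (Markovnikov) radical, which abstracts bromine from TsBr without any protic acid, so the ionisable benzylic carbamate and its stereocentre are untouched.

Step 8
Reactants: 12 (S)-4-bromo-4-methyl-1-(1,4,5,8-tetramethoxynaphthalen-2-yl)pentyl N,N-diisopropylcarbamate
Product: 13 (S)-4-methyl-4-(4,4,5,5-tetramethyl-1,3,2-dioxaborolan-2-yl)-1-(1,4,5,8-tetramethoxynaphthalen-2-yl)pentyl N,N-diisopropylcarbamate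
Conditions: NiBr2·diglyme (cat.), i-Pr-pybox (cat.), B2pin2, KOEt, i-Pr2O/DMA, rt
Reagents that add atoms: bis(pinacolato)diboron, CC1(C)OB(OC1(C)C)B2OC(C)(C)C(C)(C)O2
Why: Nickel-catalysed Miyaura-type borylation of an unactivated tertiary alkyl bromide, which runs through the tertiary radical and a nickel boryl species at room temperature, tolerates carbamates and does not involve the remote stereocentre.

Step 9
Reactants: 13 (S)-4-methyl-4-(4,4,5,5-tetramethyl-1,3,2-dioxaborolan-2-yl)-1-(1,4,5,8-tetramethoxynaphthalen-2-yl)pentyl N,N-diisopropylcarbamate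
Product: 16 (S)-2-[2,2-dimethyl-1-(1,4,5,8-tetramethoxynaphthalen-2-yl)cyclobutyl]-4,4,5,5-tetramethyl-1,3,2-dioxaborolane, via lithiated carbamate 14 (not isolated), via cyclic lithium boronate 15 (not isolated)
Conditions: LiN(i-Pr)2, Et2O/THF, −78 °C; then −78 → 35 °C (MgBr2·OEt2/MeOH if 15 persists)
Reagents that add atoms: none
Why: Proposed new method: LiN(i-Pr)2 removes the benzylic proton next to the carbamate oxygen with retention to give 14, and the tethered pinacol boronic ester captures this carbanion at once on its lithium-bearing face to give the spiro five-membered boronate 15; on warming, the ring B–CMe2 bond, which an envelope conformer places close to antiperiplanar to the C–O bond, delivers the tertiary carbon to C1 with inversion while lithium carbamate departs. The closest known reaction types are the stereospecific lithiation–borylation of secondary benzylic carbamates to tertiary boronic esters (also run with amide bases in the presence of the boronic ester) and the strain-increasing 1,2-metallate contraction of five-membered cyclic boronate complexes to cyclobutyl boronic esters. The transient borolane ring closes by attack of the carbanion on trigonal boron (five-membered, exo) and the cyclobutane closes in the 1,2-shift, formally a 4-exo-tet displacement at C1, the strain being paid for by loss of the carbamate and the return of boron to a neutral ester. The new fully substituted stereocentre is controlled by the (S)-carbamate carbon alone, relayed by retentive borylation and invertive migration to (S)-16. The step needs complete stereospecificity and migration of carbon, not of a pinacol oxygen; the tether secures both, since it makes trapping outrun racemisation of 14 and lithiation of the ring, leaves CMe2 as the only carbon on boron that can migrate and holds that bond anti to the leaving group. Ionisation of the C–O bond, which the electron-rich naphthalene favours and which would erode the stereochemistry, is held back by running the shift cold in a weakly polar ether.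

Step 10
Reactants: 16 (S)-2-[2,2-dimethyl-1-(1,4,5,8-tetramethoxynaphthalen-2-yl)cyclobutyl]-4,4,5,5-tetramethyl-1,3,2-dioxaborolane
Product: 17 (R)-2,2-dimethyl-1-(1,4,5,8-tetramethoxynaphthalen-2-yl)cyclobutan-1-ol
Conditions: NaOH, H2O2, THF/H2O, 0 °C → rt
Reagents that add atoms: hydrogen peroxide, OO
Why: Boronic ester oxidation: hydroperoxide adds to boron and the cyclobutyl carbon migrates from boron to oxygen with retention, so (S)-16 gives (R)-17 (the descriptor changes only because O outranks B), and the basic medium protects the acid-labile tertiary benzylic alcohol.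

Step 11
Reactants: 17 (R)-2,2-dimethyl-1-(1,4,5,8-tetramethoxynaphthalen-2-yl)cyclobutan-1-ol; 18 angelic acid ((Z)-2-methylbut-2-enoic acid)
Product: 21 (R)-2,2-dimethyl-1-(1,4,5,8-tetramethoxynaphthalen-2-yl)cyclobutyl (Z)-2-methylbut-2-enoate, via mixed anhydride 19 (not isolated), via lithium alkoxide 20 (not isolated)
Conditions: 18, 2,4,6-Cl3C6H2COCl, Et3N, THF, 0 °C (gives 19, filtered); 17, LiN(SiMe3)2, THF, −78 °C (gives 20); then 19 added, −78 °C → rt
Reagents that add atoms: none
Why: Acylation of a preformed lithium alkoxide by a Yamaguchi-type mixed anhydride: the alkoxide attacks the less shielded angeloyl carbonyl of 19, and the absence of acid and of nucleophilic amine during acyl transfer should keep the Z alkene from isomerising to the tiglate; the ester is put on before any oxidation because a free cyclobutanol would fragment under (NH4)2Ce(NO3)6.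

Step 12
Reactants: 21 (R)-2,2-dimethyl-1-(1,4,5,8-tetramethoxynaphthalen-2-yl)cyclobutyl (Z)-2-methylbut-2-enoate
Product: 22 (R)-1-(5,8-dimethoxy-1,4-dioxo-1,4-dihydronaphthalen-2-yl)-2,2-dimethylcyclobutyl (Z)-2-methylbut-2-enoate and 23 (R)-1-(1,4-dimethoxy-5,8-dioxo-5,8-dihydronaphthalen-2-yl)-2,2-dimethylcyclobutyl (Z)-2-methylbut-2-enoate (regioisomers, not separated)
Conditions: (NH4)2Ce(NO3)6, MeCN/H2O, 0 °C
Reagents that add atoms: water, O
Why: Oxidative demethylation of a 1,4-dimethoxyarene by tetravalent cerium, with water supplying the quinone oxygens; either ring may be oxidised and both regioisomers lead to the same naphthazarin, while the acylated tertiary alcohol cannot form the alkoxy radical that would open the cyclobutane.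

Step 13
Reactants: 22 (R)-1-(5,8-dimethoxy-1,4-dioxo-1,4-dihydronaphthalen-2-yl)-2,2-dimethylcyclobutyl (Z)-2-methylbut-2-enoate; 23 (R)-1-(1,4-dimethoxy-5,8-dioxo-5,8-dihydronaphthalen-2-yl)-2,2-dimethylcyclobutyl (Z)-2-methylbut-2-enoate
Product: 24 (R)-1-(5,8-dihydroxy-1,4-dioxo-1,4-dihydronaphthalen-2-yl)-2,2-dimethylcyclobutyl (Z)-2-methylbut-2-enoate (CNP0326301.1)
Conditions: BCl3, CH2Cl2, −78 → −20 °C; then pH 7 buffer, −78 °C → rt
Reagents that add atoms: none
Why: Chelation-assisted ether cleavage: BCl3 binds each quinone carbonyl together with its peri methoxy oxygen and chloride removes the methyl group, so both ethers should fall at low temperature while the tertiary ester and the Z alkene survive; the two regioisomers converge because the naphthazarin tautomers interconvert.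

Compound list
1 | naphthazarin (5,8-dihydroxy-1,4-naphthoquinone) | O=C1C=CC(=O)c2c(O)ccc(O)c12 | starting material
2 | naphthalene-1,4,5,8-tetrol (leuco-naphthazarin) | Oc1ccc(O)c2c(O)ccc(O)c12 | intermediate (not isolated)
3 | 1,4,5,8-tetramethoxynaphthalene | COc1ccc(OC)c2c(OC)ccc(OC)c12 | intermediate
4 | N,N-dimethyl-1-(1,4,5,8-tetramethoxynaphthalen-2-yl)methaniminium dichlorophosphate | C[N+](C)=Cc1cc(OC)c2c(OC)ccc(OC)c2c1OC.[O-]P(=O)(Cl)Cl | intermediate (not isolated)
5 | 1,4,5,8-tetramethoxynaphthalene-2-carbaldehyde | O=Cc1cc(OC)c2c(OC)ccc(OC)c2c1OC | intermediate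
6 | 4-bromo-2-methylbut-1-ene | C=C(C)CCBr | starting material
7 | (3-methylbut-3-en-1-yl)magnesium bromide | C=C(C)CC[Mg]Br | intermediate (not isolated)
8 | racemic 4-methyl-1-(1,4,5,8-tetramethoxynaphthalen-2-yl)pent-4-en-1-ol | OC(c1cc(OC)c2c(OC)ccc(OC)c2c1OC)CCC(C)=C | intermediate
9 | 4-methyl-1-(1,4,5,8-tetramethoxynaphthalen-2-yl)pent-4-en-1-one | C=C(C)CCC(=O)c1cc(OC)c2c(OC)ccc(OC)c2c1OC | intermediate
10 | (S)-4-methyl-1-(1,4,5,8-tetramethoxynaphthalen-2-yl)pent-4-en-1-ol | O[C@H](c1cc(OC)c2c(OC)ccc(OC)c2c1OC)CCC(C)=C | intermediate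
11 | (S)-4-methyl-1-(1,4,5,8-tetramethoxynaphthalen-2-yl)pent-4-en-1-yl N,N-diisopropylcarbamate | CC(C)N(C(C)C)C(=O)O[C@H](c1cc(OC)c2c(OC)ccc(OC)c2c1OC)CCC(C)=C | intermediate
12 | (S)-4-bromo-4-methyl-1-(1,4,5,8-tetramethoxynaphthalen-2-yl)pentyl N,N-diisopropylcarbamate | CC(C)N(C(C)C)C(=O)O[C@H](c1cc(OC)c2c(OC)ccc(OC)c2c1OC)CCC(C)(C)Br | intermediate
13 | (S)-4-methyl-4-(4,4,5,5-tetramethyl-1,3,2-dioxaborolan-2-yl)-1-(1,4,5,8-tetramethoxynaphthalen-2-yl)pentyl N,N-diisopropylcarbamate | CC(C)N(C(C)C)C(=O)O[C@H](c1cc(OC)c2c(OC)ccc(OC)c2c1OC)CCC(C)(C)B3OC(C)(C)C(C)(C)O3 | intermediate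
14 | α-lithiated carbamate of 13 (lithium in place of the benzylic hydrogen, configuration retained) | CC(C)N(C(C)C)C(=O)O[C@]([Li])(c1cc(OC)c2c(OC)ccc(OC)c2c1OC)CCC(C)(C)B3OC(C)(C)C(C)(C)O3 | intermediate (not isolated)
15 | lithium spiro boronate: pinacolato borate whose boron also sits in a borolane ring made of B, the carbamate- and aryl-bearing carbon, two CH2 and CMe2 | [Li+].CC(C)N(C(C)C)C(=O)O[C@]1(c3cc(OC)c4c(OC)ccc(OC)c4c3OC)CCC(C)(C)[B-]12OC(C)(C)C(C)(C)O2 | intermediate (not isolated)
16 | (S)-2-[2,2-dimethyl-1-(1,4,5,8-tetramethoxynaphthalen-2-yl)cyclobutyl]-4,4,5,5-tetramethyl-1,3,2-dioxaborolane | CC1(C)OB(OC1(C)C)[C@]2(c3cc(OC)c4c(OC)ccc(OC)c4c3OC)CCC2(C)C | intermediate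
17 | (R)-2,2-dimethyl-1-(1,4,5,8-tetramethoxynaphthalen-2-yl)cyclobutan-1-ol | O[C@]1(c2cc(OC)c3c(OC)ccc(OC)c3c2OC)CCC1(C)C | intermediate
18 | angelic acid ((Z)-2-methylbut-2-enoic acid) | C/C=C(/C)C(=O)O | starting material
19 | (Z)-2-methylbut-2-enoic 2,4,6-trichlorobenzoic anhydride | C/C=C(/C)C(=O)OC(=O)c1c(Cl)cc(Cl)cc1Cl | intermediate (not isolated)
20 | lithium (R)-2,2-dimethyl-1-(1,4,5,8-tetramethoxynaphthalen-2-yl)cyclobutan-1-olate | [Li]O[C@]1(c2cc(OC)c3c(OC)ccc(OC)c3c2OC)CCC1(C)C | intermediate (not isolated)
21 | (R)-2,2-dimethyl-1-(1,4,5,8-tetramethoxynaphthalen-2-yl)cyclobutyl (Z)-2-methylbut-2-enoate | C/C=C(/C)C(=O)O[C@]1(c2cc(OC)c3c(OC)ccc(OC)c3c2OC)CCC1(C)C | intermediate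
22 | (R)-1-(5,8-dimethoxy-1,4-dioxo-1,4-dihydronaphthalen-2-yl)-2,2-dimethylcyclobutyl (Z)-2-methylbut-2-enoate (2-substituted 5,8-dimethoxy-1,4-naphthoquinone) | C/C=C(/C)C(=O)O[C@]1(C2=CC(=O)c3c(OC)ccc(OC)c3C2=O)CCC1(C)C | intermediate
23 | (R)-1-(1,4-dimethoxy-5,8-dioxo-5,8-dihydronaphthalen-2-yl)-2,2-dimethylcyclobutyl (Z)-2-methylbut-2-enoate (6-substituted 5,8-dimethoxy-1,4-naphthoquinone) | C/C=C(/C)C(=O)O[C@]1(c2cc(OC)c3C(=O)C=CC(=O)c3c2OC)CCC1(C)C | intermediate
24 | (R)-1-(5,8-dihydroxy-1,4-dioxo-1,4-dihydronaphthalen-2-yl)-2,2-dimethylcyclobutyl (Z)-2-methylbut-2-enoate, CNP0326301.1 | C/C=C(/C)C(=O)O[C@]1(C2=CC(=O)c3c(O)ccc(O)c3C2=O)CCC1(C)C | target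

Total step count: 13
Longest linear sequence: 13 steps (1 → 24); 6 and 18 enter as bought materials.

Steps most likely to fail

Step 9 (ring-contracting lithiation–borylation). The cyclic boronate may fail to undergo the strain-building shift: it may reopen, migrate a pinacol oxygen in place of carbon, or ionise at the benzylic C–O bond with loss of stereochemical fidelity. An invertive internal borylation would only call for the (R,R)-catalyst in step 5. Fallback by known chemistry, setting out from 3 and rejoining at 17: bromination of 3 with NBS in MeCN should give 2-bromo-1,4,5,8-tetramethoxynaphthalene F1. Bromine–lithium exchange (n-BuLi, THF, −78 °C) gives 2-lithio-1,4,5,8-tetramethoxynaphthalene F2. Addition of F2 to commercial 2,2-dimethylcyclobutanone in the presence of CeCl3 (to limit enolisation) gives, after aqueous work-up, racemic 2,2-dimethyl-1-(1,4,5,8-tetramethoxynaphthalen-2-yl)cyclobutan-1-ol F3. Preparative chromatography on a chiral stationary phase then removes (S)-2,2-dimethyl-1-(1,4,5,8-tetramethoxynaphthalen-2-yl)cyclobutan-1-ol F4 and delivers (R)-17, with the configuration to be assigned by anomalous-dispersion crystallography.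

Step 11 (angeloylation of the hindered tertiary alkoxide). Acyl transfer to the very crowded alkoxide may be so slow that Z-to-E isomerisation of the angeloyl unit or attack at the trichlorobenzoyl carbonyl takes over. Fallback, setting out from 17 (through alkoxide 20) and rejoining at 21: acylation with 2-[bis(2,2,2-trifluoroethoxy)phosphoryl]propanoyl chloride, a saturated acyl donor with no alkene geometry to lose, so that forcing conditions are permitted. This gives (R)-2,2-dimethyl-1-(1,4,5,8-tetramethoxynaphthalen-2-yl)cyclobutyl 2-[bis(2,2,2-trifluoroethoxy)phosphoryl]propanoate F5. Still–Gennari olefination of F5 with acetaldehyde (KN(SiMe3)2, 18-crown-6, THF, −78 °C) then builds the Z-trisubstituted alkene after the ester bond is in place and gives 21.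

Step 13 (cleavage of the peri methyl ethers). Lewis-acid ionisation of the tertiary ester C–O bond may compete, above all in regioisomer 23, where that carbon sits on the methoxy-bearing ring; HCl released on quenching may also isomerise the Z alkene. Fallback, setting out from the mixture of 22 and 23 and rejoining at 24: oxidative demethylation with AgO and 6 M HNO3 in acetone converts the remaining dimethoxyarene ring of either regioisomer into a second quinone. Both give the same (R)-2,2-dimethyl-1-(1,4,5,8-tetraoxo-1,4,5,8-tetrahydronaphthalen-2-yl)cyclobutyl (Z)-2-methylbut-2-enoate F6. Two-electron reduction of F6 with aqueous Na2S2O4 then gives 24 without any Lewis acid.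

Further compounds
F1 | step 9 | 2-bromo-1,4,5,8-tetramethoxynaphthalene | Brc1cc(OC)c2c(OC)ccc(OC)c2c1OC
F2 | step 9 | 2-lithio-1,4,5,8-tetramethoxynaphthalene | [Li]c1cc(OC)c2c(OC)ccc(OC)c2c1OC
F3 | step 9 | racemic 2,2-dimethyl-1-(1,4,5,8-tetramethoxynaphthalen-2-yl)cyclobutan-1-ol | OC1(c2cc(OC)c3c(OC)ccc(OC)c3c2OC)CCC1(C)C
F4 | step 9 | (S)-2,2-dimethyl-1-(1,4,5,8-tetramethoxynaphthalen-2-yl)cyclobutan-1-ol | O[C@@]1(c2cc(OC)c3c(OC)ccc(OC)c3c2OC)CCC1(C)C
F5 | step 11 | (R)-2,2-dimethyl-1-(1,4,5,8-tetramethoxynaphthalen-2-yl)cyclobutyl 2-[bis(2,2,2-trifluoroethoxy)phosphoryl]propanoate (both epimers at the phosphonate carbon) | CC(C(=O)O[C@]1(c2cc(OC)c3c(OC)ccc(OC)c3c2OC)CCC1(C)C)P(=O)(OCC(F)(F)F)OCC(F)(F)F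
F6 | step 13 | (R)-2,2-dimethyl-1-(1,4,5,8-tetraoxo-1,4,5,8-tetrahydronaphthalen-2-yl)cyclobutyl (Z)-2-methylbut-2-enoate | C/C=C(/C)C(=O)O[C@]1(C2=CC(=O)C3=C(C2=O)C(=O)C=CC3=O)CCC1(C)C
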